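## Retrosynthetic overview

1. Target ⇐ α-methylene lactone masked as its Me2N–CH2 adduct; C14 methacrylate ⇐ enal ⇐ dimethyl acetal; both acetates ⇐ one-pot reduction/acetylation of a C6 ketone and a C1 aldehyde (side-chain ozonolysis).
2. Carbocycle (second ring) ⇐ aldol cyclodehydration forming C5=C10 from a C6/C10 diketone; C8–C9 ⇐ aldol of 1,1-dimethoxyacetone onto a lactol aldehyde.
3. Key disconnection C6–C7: the lithiated 1,3-dithiane of (S)-citronellal (acyl anion) adds 1,4 to a (5S)-menthyloxybutenolide and the enolate is trapped in a Mannich reaction; the γ-lactone (first ring) comes from the butenolide.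
4. Stereocontrol: C4 from citronellal; C7 from the menthyl acetal; C8 by Felkin–Anh aldol and trans lactonisation; C6 by equatorial hydride delivery.

Assumption and labels: the SMILES is read as (4S,6S,7S,8R), a trans-fused lactone whose C7–C11 bond is cis to the C6 acetoxy group; "C1–C14" are atom labels (C1–C4 side chain, ring C5=C10/C6/C7/C8/C9, lactone C11–C13, C14 on C10), plain numbers are compounds.

## Route

Step 1
Reactants: 1 (S)-citronellal; 2 propane-1,3-dithiol
Product: 3 2-[(2S)-2,6-dimethylhept-5-en-1-yl]-1,3-dithiane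
Conditions: BF3·OEt2 (0.1 equiv), CH2Cl2, −20 °C, slow addition of 1 to 2
Reagents that add atoms: none
Why: Lewis-acid dithioacetalisation (Corey–Seebach dithiane formation) turns the aldehyde carbon, the future C6, into a masked acyl anion, with inverse addition at low temperature so that thiol capture outruns the carbonyl-ene cyclisation of citronellal and the C4 centre stays untouched.

Step 2
Reactants: 4 5-hydroxyfuran-2(5H)-one; 5 (+)-menthol
Product: 6 (5S)-5-[(1S,2R,5S)-menthyloxy]furan-2(5H)-one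
Conditions: CSA (cat.), PhMe, reflux (Dean–Stark); crystallisation from hexane, mother liquor re-equilibrated with CSA
Reagents that add atoms: none
Why: Acid-catalysed acetalisation of the pseudo-acid gives both acetal epimers, and crystallisation-induced epimerisation funnels them into the crystalline (5S) diastereomer, the mirror image of the familiar (5R)-l-menthyloxy building block.

Step 3
Reactants: 3 2-[(2S)-2,6-dimethylhept-5-en-1-yl]-1,3-dithiane; 6 (5S)-5-[(1S,2R,5S)-menthyloxy]furan-2(5H)-one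
Product: 9 (3R,4S)-3-[(dimethylamino)methyl]-4-{2-[(2S)-2,6-dimethylhept-5-en-1-yl]-1,3-dithian-2-yl}-5-hydroxyoxolan-2-one (lactol), via lithium enolate 7 (not isolated), via Mannich adduct 8 (not isolated)
Conditions: n-BuLi, THF, −25 °C; DMPU, then 6, −78 °C; [CH2=NMe2]I, −78 → −20 °C; then 1 M HCl, THF–H2O, 45 °C
Reagents that add atoms: N,N-dimethylmethyleneiminium iodide, C=[N+](C)C.[I-]; water, O
Why: Key step, in which the 2-lithio-1,3-dithiane from 3 (Corey–Seebach acyl anion equivalent) adds 1,4 to the butenolide anti to the menthyloxy group, joining the former aldehyde carbon C6 to the β-carbon C7 and fixing C7 as S, the enolate is trapped trans to the new substituent by the iminium salt (Mannich reaction) to plant the masked exocyclic methylene, and the acidic work-up hydrolyses the menthyl acetal to the lactol.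

Step 4
Reactants: 9 lactol from step 3; 10 1,1-dimethoxypropan-2-one
Product: 12 (3R,4S,5R)-5-(3,3-dimethoxy-2-oxopropyl)-3-[(dimethylamino)methyl]-4-{2-[(2S)-2,6-dimethylhept-5-en-1-yl]-1,3-dithian-2-yl}oxolan-2-one, via hydroxy acid 11 (not isolated)
Conditions: 10, LiN(i-Pr)2 (from n-BuLi, i-Pr2NH; 2.5 equiv), THF, −78 °C; then 9, −78 → −40 °C; 1 M HCl to pH 3, rt
Reagents that add atoms: none
Why: Kinetic lithium-enolate aldol addition to the ring-opened aldehyde–carboxylate form of the lactol follows the Felkin–Anh model with the bulky dithianyl carbon anti to the nucleophile, giving the 7,8-anti adduct that closes on acidification to the (8R) trans-4,5-disubstituted γ-lactone, which is also the thermodynamically preferred isomer.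

Step 5
Reactants: 12 keto lactone dithiane from step 4
Product: 13 (3R,4S,5R)-5-(3,3-dimethoxy-2-oxopropyl)-3-[(dimethylamino)methyl]-4-[(3S)-3,7-dimethyloct-6-enoyl]oxolan-2-one
Conditions: PhI(OCOCF3)2 (1.5 equiv), CF3CO2H (1.1 equiv), MeCN–H2O 9:1, 0 °C, 15 min
Reagents that add atoms: water, O
Why: Oxidative dethioacetalisation with the hypervalent iodine reagent (Stork–Zhao conditions) unmasks the C6 ketone within minutes while the amine is shielded as its trifluoroacetate salt and the trisubstituted alkene, lactone and keto acetal are left alone.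

Step 6
Reactants: 13 diketone from step 5
Product: 14 (3R,3aS,7aR)-6-(dimethoxymethyl)-3-[(dimethylamino)methyl]-5-[(2S)-6-methylhept-5-en-2-yl]-3,3a,7,7a-tetrahydro-1-benzofuran-2,4-dione
Conditions: CSA (1.3 equiv), 4 Å molecular sieves, PhMe, 60 °C
Reagents that add atoms: none
Why: Acid-catalysed intramolecular aldol cyclodehydration (the ring-closing half of a Robinson annulation) can form a six-membered ring only by attack of the C5 enol on the activated C10 keto-acetal carbonyl, which does not usefully enolise towards C14, so the tetrasubstituted C5=C10 enone and the carbocycle form without touching C7 or C8.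

Step 7
Reactants: 14 bicyclic enone from step 6
Product: 15 (4S)-4-[(3R,3aS,7aR)-6-(dimethoxymethyl)-3-[(dimethylamino)methyl]-2,4-dioxo-2,3,3a,4,7,7a-hexahydro-1-benzofuran-5-yl]pentanal
Conditions: O3, CF3CO2H (1.1 equiv), CH2Cl2, −78 °C; PPh3, −78 °C → rt
Reagents that add atoms: ozone, [O-][O+]=O
Why: Ozonolysis with reductive work-up cleaves only the electron-rich trisubstituted side-chain alkene, because the tetrasubstituted ring alkene is deactivated by conjugation to the ketone and the amine is protected as its ammonium salt.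

Step 8
Reactants: 15 keto aldehyde from step 7
Product: 17 (4S)-4-[(3R,3aS,4S,7aR)-4-acetoxy-6-(dimethoxymethyl)-3-[(dimethylamino)methyl]-2-oxo-2,3,3a,4,7,7a-hexahydro-1-benzofuran-5-yl]pentyl acetate, via diol 16 (not isolated)
Conditions: LiBH(sec-Bu)3 (3 equiv), THF, −78 °C; then Ac2O (6 equiv), DMAP (0.3 equiv), −78 → 0 °C
Reagents that add atoms: acetic anhydride, CC(=O)OC(C)=O
Why: The bulky trialkylborohydride reduces the aldehyde and adds 1,2 to the fully substituted enone from the equatorial direction (the axial path is blocked by the axial C8 hydrogen), giving the axial (6S) alkoxide cis to the C7–C11 bond, and immediate DMAP-catalysed acetylation of both lithium alkoxides installs the two acetates before the C6 alkoxide can attack the lactone.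

Step 9
Reactants: 17 diacetate acetal from step 8
Product: 18 (4S)-4-[(3R,3aS,4S,7aR)-4-acetoxy-3-[(dimethylamino)methyl]-6-formyl-2-oxo-2,3,3a,4,7,7a-hexahydro-1-benzofuran-5-yl]pentyl acetate
Conditions: TsOH·H2O (1.2 equiv), acetone–H2O 10:1, rt
Reagents that add atoms: water, O
Why: Mild acid hydrolysis of the allylic dimethyl acetal (acetal deprotection) releases the C14 enal while the amine sits as its tosylate salt and the acetates and lactone survive.

Step 10
Reactants: 18 enal from step 9
Product: 19 (4S)-4-[(3R,3aS,4S,7aR)-4-acetoxy-3-[(dimethylamino)methyl]-6-(hydroxymethyl)-2-oxo-2,3,3a,4,7,7a-hexahydro-1-benzofuran-5-yl]pentyl acetate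
Conditions: NaBH4, CeCl3·7H2O, MeOH, −40 °C
Reagents that add atoms: none
Why: Luche reduction delivers hydride 1,2 to the enal only, leaving the acetates, the lactone and the amine untouched.

Step 11
Reactants: 19 allylic alcohol from step 10
Product: 20 {(3R,3aS,4S,7aR)-4-acetoxy-5-[(2S)-5-acetoxypentan-2-yl]-3-[(dimethylamino)methyl]-2-oxo-2,3,3a,4,7,7a-hexahydro-1-benzofuran-6-yl}methyl 2-methylprop-2-enoate
Conditions: methacrylic anhydride, Et3N, DMAP (cat.), CH2Cl2, 0 °C
Reagents that add atoms: methacrylic anhydride, C=C(C)C(=O)OC(=O)C(C)=C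
Why: DMAP-catalysed acylation (Steglich-type esterification with the anhydride) of the only free hydroxyl installs the methacrylate.

Step 12
Reactants: 20 amino methacrylate from step 11
Product: 22 {(3aS,4S,7aR)-4-acetoxy-5-[(2S)-5-acetoxypentan-2-yl]-3-methylidene-2-oxo-2,3,3a,4,7,7a-hexahydro-1-benzofuran-6-yl}methyl 2-methylprop-2-enoate (target), via ammonium iodide 21 (not isolated)
Conditions: MeI (10 equiv), MeCN, rt; evaporate; NaHCO3, H2O–EtOAc, rt
Reagents that add atoms: none
Why: Exhaustive N-methylation followed by bicarbonate-induced β-elimination of trimethylamine (Hofmann-type E1cB elimination) unveils the α-methylene lactone under conditions mild enough for the three other esters.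

## Compound list

1 | (S)-citronellal, (3S)-3,7-dimethyloct-6-enal | O=CC[C@@H](C)CCC=C(C)C | starting material
2 | propane-1,3-dithiol | SCCCS | starting material
3 | 2-[(2S)-2,6-dimethylhept-5-en-1-yl]-1,3-dithiane | S1CCCSC1C[C@@H](C)CCC=C(C)C | intermediate
4 | 5-hydroxyfuran-2(5H)-one | O=C1C=CC(O)O1 | starting material
5 | (+)-menthol, (1S,2R,5S)-5-methyl-2-(propan-2-yl)cyclohexan-1-ol | O[C@H]1C[C@@H](C)CC[C@@H]1C(C)C | starting material
6 | (5S)-5-[(1S,2R,5S)-menthyloxy]furan-2(5H)-one | C1=CC(=O)O[C@@H]1O[C@H]2C[C@@H](C)CC[C@@H]2C(C)C | intermediate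
7 | lithium enolate of the 1,4-adduct of lithiated 3 to 6 (C7 S, dithianyl trans to menthyloxy) | S1CCCSC1(C[C@@H](C)CCC=C(C)C)[C@H]2C=C(O[Li])O[C@@H]2O[C@H]3C[C@@H](C)CC[C@@H]3C(C)C | intermediate
8 | (3R,4S,5S)-3-[(dimethylamino)methyl]-4-{2-[(2S)-2,6-dimethylhept-5-en-1-yl]-1,3-dithian-2-yl}-5-[(1S,2R,5S)-menthyloxy]oxolan-2-one | S1CCCSC1(C[C@@H](C)CCC=C(C)C)[C@H]2[C@H](CN(C)C)C(=O)O[C@@H]2O[C@H]3C[C@@H](C)CC[C@@H]3C(C)C | intermediate
9 | (3R,4S)-3-[(dimethylamino)methyl]-4-{2-[(2S)-2,6-dimethylhept-5-en-1-yl]-1,3-dithian-2-yl}-5-hydroxyoxolan-2-one (lactol, both anomers) | S1CCCSC1(C[C@@H](C)CCC=C(C)C)[C@H]2[C@H](CN(C)C)C(=O)OC2O | intermediate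
10 | 1,1-dimethoxypropan-2-one | CC(=O)C(OC)OC | starting material
11 | (2R,3S,4R)-2-[(dimethylamino)methyl]-3-{2-[(2S)-2,6-dimethylhept-5-en-1-yl]-1,3-dithian-2-yl}-4-hydroxy-7,7-dimethoxy-6-oxoheptanoic acid | S1CCCSC1(C[C@@H](C)CCC=C(C)C)[C@@H]([C@H](CN(C)C)C(=O)O)[C@H](O)CC(=O)C(OC)OC | intermediate
12 | (3R,4S,5R)-5-(3,3-dimethoxy-2-oxopropyl)-3-[(dimethylamino)methyl]-4-{2-[(2S)-2,6-dimethylhept-5-en-1-yl]-1,3-dithian-2-yl}oxolan-2-one | S1CCCSC1(C[C@@H](C)CCC=C(C)C)[C@H]2[C@H](CN(C)C)C(=O)O[C@@H]2CC(=O)C(OC)OC | intermediate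
13 | (3R,4S,5R)-5-(3,3-dimethoxy-2-oxopropyl)-3-[(dimethylamino)methyl]-4-[(3S)-3,7-dimethyloct-6-enoyl]oxolan-2-one | O=C(C[C@@H](C)CCC=C(C)C)[C@H]1[C@H](CN(C)C)C(=O)O[C@@H]1CC(=O)C(OC)OC | intermediate
14 | (3R,3aS,7aR)-6-(dimethoxymethyl)-3-[(dimethylamino)methyl]-5-[(2S)-6-methylhept-5-en-2-yl]-3,3a,7,7a-tetrahydro-1-benzofuran-2,4-dione (trans-fused) | COC(OC)C1=C([C@@H](C)CCC=C(C)C)C(=O)[C@H]2[C@H](CN(C)C)C(=O)O[C@@H]2C1 | intermediate
15 | (4S)-4-[(3R,3aS,7aR)-6-(dimethoxymethyl)-3-[(dimethylamino)methyl]-2,4-dioxo-2,3,3a,4,7,7a-hexahydro-1-benzofuran-5-yl]pentanal | COC(OC)C1=C([C@@H](C)CCC=O)C(=O)[C@H]2[C@H](CN(C)C)C(=O)O[C@@H]2C1 | intermediate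
16 | (3R,3aR,4S,7aR)-6-(dimethoxymethyl)-3-[(dimethylamino)methyl]-4-hydroxy-5-[(2S)-5-hydroxypentan-2-yl]-3a,4,7,7a-tetrahydro-1-benzofuran-2(3H)-one (formed as its dilithium alkoxide; 4-OH cis to the C3a–C3 bond) | COC(OC)C1=C([C@@H](C)CCCO)[C@@H](O)[C@H]2[C@H](CN(C)C)C(=O)O[C@@H]2C1 | intermediate
17 | (4S)-4-[(3R,3aS,4S,7aR)-4-acetoxy-6-(dimethoxymethyl)-3-[(dimethylamino)methyl]-2-oxo-2,3,3a,4,7,7a-hexahydro-1-benzofuran-5-yl]pentyl acetate | COC(OC)C1=C([C@@H](C)CCCOC(C)=O)[C@@H](OC(C)=O)[C@H]2[C@H](CN(C)C)C(=O)O[C@@H]2C1 | intermediate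
18 | (4S)-4-[(3R,3aS,4S,7aR)-4-acetoxy-3-[(dimethylamino)methyl]-6-formyl-2-oxo-2,3,3a,4,7,7a-hexahydro-1-benzofuran-5-yl]pentyl acetate | O=CC1=C([C@@H](C)CCCOC(C)=O)[C@@H](OC(C)=O)[C@H]2[C@H](CN(C)C)C(=O)O[C@@H]2C1 | intermediate
19 | (4S)-4-[(3R,3aS,4S,7aR)-4-acetoxy-3-[(dimethylamino)methyl]-6-(hydroxymethyl)-2-oxo-2,3,3a,4,7,7a-hexahydro-1-benzofuran-5-yl]pentyl acetate | OCC1=C([C@@H](C)CCCOC(C)=O)[C@@H](OC(C)=O)[C@H]2[C@H](CN(C)C)C(=O)O[C@@H]2C1 | intermediate
20 | {(3R,3aS,4S,7aR)-4-acetoxy-5-[(2S)-5-acetoxypentan-2-yl]-3-[(dimethylamino)methyl]-2-oxo-2,3,3a,4,7,7a-hexahydro-1-benzofuran-6-yl}methyl 2-methylprop-2-enoate | C=C(C)C(=O)OCC1=C([C@@H](C)CCCOC(C)=O)[C@@H](OC(C)=O)[C@H]2[C@H](CN(C)C)C(=O)O[C@@H]2C1 | intermediate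
21 | N-methyl quaternary ammonium iodide of 20 (trimethylammoniomethyl on C3 of the lactone) | C=C(C)C(=O)OCC1=C([C@@H](C)CCCOC(C)=O)[C@@H](OC(C)=O)[C@H]2[C@H](C[N+](C)(C)C)C(=O)O[C@@H]2C1.[I-] | intermediate
22 | {(3aS,4S,7aR)-4-acetoxy-5-[(2S)-5-acetoxypentan-2-yl]-3-methylidene-2-oxo-2,3,3a,4,7,7a-hexahydro-1-benzofuran-6-yl}methyl 2-methylprop-2-enoate | C=C(C)C(=O)OCC1=C([C@@H](C)CCCOC(C)=O)[C@@H](OC(C)=O)[C@H]2C(=C)C(=O)O[C@@H]2C1 | target

## Step count and risks

Total steps: 12. Longest linear sequence: 11 (from (S)-citronellal 1 through steps 1 and 3–12); step 2 is a one-step branch to butenolide 6.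

Steps most likely to fail:

Step 4 (aldol on the lactol). The aldehyde is neopentyl-like and enolisable, so addition may be slow and the Felkin–Anh preference modest. Fallback, setting out from lactol 9 and returning at keto lactone 12: build C8–C9 by olefination and let C8 settle under thermodynamic control. Wittig reaction of 9 with the stabilised ylide Ph3P=CHC(=O)CH(OMe)2 (PhMe, 60 °C) gives the (E)-enone acid F1. Catalytic DBU then closes the lactone by reversible intramolecular oxa-Michael addition of the carboxylate to C8, which favours the 7,8-trans lactone 12.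

Step 6 (ring-closing aldol). Enolisation of the C10 ketone towards C9 can expel the lactone oxygen (retro-oxa-Michael); the opened enone would aromatise after cyclisation, and acid may also epimerise C7. Fallback, setting out from hydroxy acid 11 (taken up at neutral pH before lactonisation) and returning at enone 14: carry O8 as a silyl ether instead of the lactone while the carbocycle is made. Esterification with TMSCHN2 and silylation (TBSCl, imidazole) give the methyl ester silyl ether F2. PhI(OCOCF3)2 as in step 5 gives the diketone F3. Piperidinium acetate in PhMe closes the cyclohexenone F4; a β-silyloxy ketone eliminates far less readily than the β-acyloxy ketone. HF·pyridine then removes the silyl group and the freed C8 hydroxyl lactonises onto the methyl ester (CSA, PhMe) to give 14.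

Step 8 (C6 reduction and acetylation). The facial selectivity of LiBH(sec-Bu)3 on the hindered enone is not guaranteed, and the cis C6 alkoxide may attack the lactone carbonyl (translactonisation) before it is acetylated. Fallback, setting out from aldehyde 15 and returning at diacetate 17: invert rather than select. Luche reduction (NaBH4, CeCl3·7H2O, MeOH, −78 °C) attacks axially and gives the C6-epimeric diol F5, whose equatorial hydroxyl is trans to C11 and cannot close a cis lactone. A double Mitsunobu reaction (PPh3, DIAD, AcOH) then esterifies the primary alcohol and displaces the activated C6 hydroxyl with inversion to give 17.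

Further compounds

F1 | step 4 | (E)-enone acid from Wittig reaction of 9 (C7 and C11 configured as in 9, C8=C9 E): 2-[(dimethylamino)methyl]-3-{2-[(2S)-2,6-dimethylhept-5-en-1-yl]-1,3-dithian-2-yl}-7,7-dimethoxy-6-oxohept-4-enoic acid | S1CCCSC1(C[C@@H](C)CCC=C(C)C)[C@@H]([C@H](CN(C)C)C(=O)O)/C=C/C(=O)C(OC)OC
F2 | step 6 | methyl ester tert-butyldimethylsilyl ether of hydroxy acid 11 | S1CCCSC1(C[C@@H](C)CCC=C(C)C)[C@@H]([C@H](CN(C)C)C(=O)OC)[C@H](O[Si](C)(C)C(C)(C)C)CC(=O)C(OC)OC
F3 | step 6 | open-chain C6/C10 diketone (methyl ester, C8 silyl ether) from dethioacetalisation of F2 | O=C(C[C@@H](C)CCC=C(C)C)[C@@H]([C@H](CN(C)C)C(=O)OC)[C@H](O[Si](C)(C)C(C)(C)C)CC(=O)C(OC)OC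
F4 | step 6 | cyclohexenone from aldol cyclodehydration of F3: methyl 3-(dimethylamino)-2-[6-silyloxy-4-(dimethoxymethyl)-3-((2S)-6-methylhept-5-en-2-yl)-2-oxocyclohex-3-en-1-yl]propanoate (C7 S, C8 R, C11 R in target labels) | COC(OC)C1=C([C@@H](C)CCC=C(C)C)C(=O)[C@@H]([C@H](CN(C)C)C(=O)OC)[C@H](O[Si](C)(C)C(C)(C)C)C1
F5 | step 8 | C6 epimer of diol 16 (6-hydroxyl equatorial, trans to the C7–C11 bond) | COC(OC)C1=C([C@@H](C)CCCO)[C@H](O)[C@H]2[C@H](CN(C)C)C(=O)O[C@@H]2C1
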